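## The problem

Atoms are numbered as in a clerodane (C1–C10 for the two six-membered carbocycles, C11–C16 for the atoms of ring C and the furan, C17 and C20 for the methyl groups on C8 and C9, C18 and C19 for the lactone carbonyl and its CH2–O), and β is the face of H-10. The target is a compact pentacycle in which three rings meet at C10: ring A (C5–C10, with the 7α-acetate), ring B (C1–C5 and C10, with the C3=C4 alkene and the 2α-hydroxyl) and the seven-membered ring C (C1, C10, C9, C11, C12, C13, C16, with the C12 ketone, fused to the furan). The γ-lactone bridges C4 and C5. There are seven stereocentres, two of them quaternary (C5 and C9). C19, C20 and the acetoxy group are syn-axial on the α face of ring A, so all three fusions at C10 are trans and C7 is severely hindered. Control can only flow one way: C9 can set C8 in a sigmatropic shift, C8 sets C7 only in the Felkin sense (the 7β epimer), and the tether centres can set C5 and C10 in a cycloaddition. The finished tricycle can then set C7 (hydride forced to the β face by C19 and C20), C1 (epimerisable, hence thermodynamic) and C2 (axial hydride). The furan (acid, electrophilic oxidants), the γ-hydroxy-α,β-unsaturated lactone and the acetate (base) and the acidic C1–H will not survive rough treatment, and the C12 ketone competes for every base and hydride. The enabling feature is that rings A and B share the C5–C10 bond and that the lactone α-carbon C4 lies in ring B. C4=C5 with C18 and C19 is therefore a 4-substituted butenolide, and C3=C2–C1=C10 is a vinyl group on the C1=C10 alkene of ring C, so an intramolecular [4+2] can form C5–C10 and C3–C4 and close rings A and B together.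

## Retrosynthesis

**C2–H (38 to 37).** The last bond cut is the C2–H bond of the allylic alcohol, which leads back to ene-dione 37. A Luche reduction is asked to deliver hydride axially from the β face. Setting C2 directly by hydroboration is not relied on, because the face of that addition cannot be predicted with confidence and C1 would be fixed with it.

**C2–O and C3=C4 (37 to 36 to 33).** The C2 oxygen comes from anti-Markovnikov hydration of the furan-conjugated C1=C2 alkene (diol 36; the C12 ketone may be reduced in passing and is restored on going to 37). The C3=C4 alkene cannot be made from a C2 ketone by enolate chemistry, because that ketone enolises toward C1 (furylic and vinylogous to C12) and not toward C3. The leaving group is therefore placed on C4 before any C2 carbonyl exists: selenide 33 loses PhSeOH toward C3 during the oxidative work-up of the hydroboration.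

**C4–Se and the C7 oxygen (33 to 31 to 29 to 28).** The selenide is cut back to the lactone enolate of diketone 29. Diphenyl diselenide is chosen because it reacts with lactone enolates but not with ketone enolates, so the C7 and C12 ketones need no protection. The acetate is put on after this step, since an acetate would compete for the base. The C7 oxygen is carried through the cycloaddition as the 7β-hydroxyl of 28 and inverted afterwards (29, then reduction from the β face). In the chair-like cycloaddition geometry that leads to the target, a 7α substituent would be axial and syn to C19 and C20, whereas the 7β-hydroxyl is equatorial and supports that geometry. The 7β epimer is also the Felkin product of the aldol step, so the detour costs no extra steps compared with correcting C7 before the cycloaddition.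

**C5–C10 and C3–C4 (28 to 27, key step).** Cutting both bonds opens rings A and B and removes three stereocentres (C4, C5, C10). Triene 27 has a finished ring C and only three stereocentres (C7, C8, C9). A stepwise annulation would have to build the C5 quaternary centre and the trans fusion separately. The forward reaction must be endo with respect to the lactone carbonyl and must take the diene face that puts C20 axial.

**Ring C and the diene (27 to 26).** The C1=C10 double bond and the vinyl terminus are cut together by ring-closing enyne metathesis of the 2-ethynylfuran and the propenyl group on C9. The neighbouring option, vinylation of an enol triflate of a C1 ketone, needs a furan-fused 1,5-dione in which the two ketones would have to be told apart. The metathesis makes ring and diene in one step from acyclic 26.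

**Butenolide and C6–C7 (26 to 24 to 23 to 19 + 22).** The butenolide is cut at C4=C5 and C18–O (ketenylidene ylide on the α-ketol 24). The C6–C7 bond is cut by a Mukaiyama aldol between aldehyde 19 and the enol silane 22 of protected hydroxyacetone 20. The aldol must follow Felkin–Anh control by the C8 methyl and the quaternary C9.

**C12–C13 (19 to 18 to 12 + 16).** The furyl ketone is cut at C12–C13. Lactone 12 serves as the acylating agent for the furyllithium from bromide 16 (from 3-bromofuran 13 through iodide 15). A single addition gives the ketone and frees the C7 alcohol for oxidation to 19, without protecting groups.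

**C8–C9 (12 to 10 to 9 to 5 to 4 to 3 to 1).** Lactone 12 comes from diol 10 by oxidation at the less hindered end, and 10 comes from lactone 9. The C8–C9 bond, with the quaternary centre and its tertiary neighbour, is cut by an Ireland–Claisen rearrangement of propanoate 5. The single carbinol centre of 4, made by CBS reduction of enone 3 (one step from alkyne 1), is transferred to C9 and C8 through a chair transition state. Every later stereocentre descends from this one.

## Roads not taken

**Alternative 1:** the C19–O bond is cut, and the lactone is closed late by carboxylate-directed C–H oxidation. Pd(OAc)2 with an N-acetyl amino acid ligand and tert-butyl hydroperoxide would palladate the angular methyl of alkenyl acid A1 and form the C–O bond to give decalin butenolide A2.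
- Merits: the decalin can be built by standard annulation chemistry, the lactone is absent during most of the route, and no diene-face question arises.
- Weak points: the directing carboxylate sits on an sp2 carbon and the methyl is γ to it, so a six-membered palladacycle on an unsaturated acid is required. Allylic and C6 methylene C–H bonds and the alkene compete under peroxide conditions. A2 still lacks the furan and ring C, so the C1–C16 bond has to be made afterwards at a methylene.
- Comparison: this road is better for setting the A/B stereocentres by established means. The chosen plan obtains the C18/C19 oxidation pattern from the dienophile at no cost and has ring C in place before the decalin exists.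

**Alternative 2:** the C1–C16 bond is cut. Under Pd2(dba)3, 4,5-bis(diphenylphosphino)-9,9-dimethylxanthene and K3PO4, the α'-enolate of the ring B enone in bromofuran A3 would displace bromide and close ring C, giving pentacyclic ketone A4.
- Merits: A4 has the same structure as compound 37 of the chosen route, C1 is stereoconvergent, and only the Luche reduction follows. After its key step this road is shorter than the chosen one (one operation against six).
- Weak points: A3 is a trans-decalin ene-dione with C5, C8, C9 and C10 already set, and nothing in this plan makes that easier than 27. The ene-dione must survive base at elevated temperature. The reductive elimination forms a seven-membered ring at a carbon next to C10, which is flanked by two quaternary centres.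
- Comparison: the chosen plan sets against the shorter endgame a key step that closes two rings and sets three stereocentres from a precursor whose stereocentres all derive from one catalytic reduction.

**Alternative 3:** the C9–C11 bond is cut. Cu(acac)2 would convert diazoketone A5 into a carbenoid that adds to the exocyclic methylene on ring A, giving the spiro-cyclopropane A6. Reductive scission of the cyclopropane would then reveal the C20 methyl.
- Merits: ring C and the quaternary C9 are made together on a rigid framework, and the methyl is revealed by a known type of cyclopropyl ketone cleavage.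
- Weak points: the carbenoid can insert into the C1–H or C10–H bonds. The face of addition decides C9. The reductive opening must cleave the bond to CH2 and not the one to C9, in a molecule that holds a γ-oxygenated butenolide and a furyl ketone, both sensitive to electron-transfer reductants. Deprotection still follows.
- Comparison: this road is better in that C9 is set on a conformationally defined ring. The chosen plan sets C9 early by chirality transfer and needs no late reductive step near the butenolide.

Key step: step 16

Step 1
Reactants: 1 tert-butyl(but-3-yn-1-yloxy)dimethylsilane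
Product: 3 (E)-6-(tert-butyldimethylsilyloxy)-4-methylhex-3-en-2-one, via alkenylalane 2 (not isolated)
Conditions: Me3Al, Cp2ZrCl2 (0.2 equiv), CH2Cl2, 0 °C → rt; then CH3COCl, Pd(PPh3)4 (5 mol %), ZnCl2 (0.2 equiv), THF, 0 °C → rt
Reagents that add atoms: trimethylaluminium, C[Al](C)C; acetyl chloride, CC(=O)Cl
Why: Zirconium-catalysed syn-methylalumination of the terminal alkyne (Negishi carboalumination) puts methyl on the internal carbon; Pd-catalysed acylation of the alkenylalane proceeds with retention and gives the (E)-enone.

Step 2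
Reactants: 3 (E)-6-(tert-butyldimethylsilyloxy)-4-methylhex-3-en-2-one
Product: 4 (S,E)-6-(tert-butyldimethylsilyloxy)-4-methylhex-3-en-2-ol
Conditions: (R)-1-methyl-3,3-diphenyltetrahydro-1H,3H-pyrrolo[1,2-c][1,3,2]oxazaborole (0.1 equiv), catecholborane, toluene, −78 °C
Reagents that add atoms: none
Why: Corey–Bakshi–Shibata reduction; the alkenyl group acts as the large substituent, so the (R)-catalyst should give the (S)-carbinol, and catecholborane at low temperature spares the alkene.

Step 3
Reactants: 4 (S,E)-6-(tert-butyldimethylsilyloxy)-4-methylhex-3-en-2-ol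
Product: 5 (S,E)-6-(tert-butyldimethylsilyloxy)-4-methylhex-3-en-2-yl propanoate
Conditions: CH3CH2COCl, pyridine, 4-(dimethylamino)pyridine (5 mol %), CH2Cl2, 0 °C → rt
Reagents that add atoms: propanoyl chloride, CCC(=O)Cl
Why: Standard acylation of a secondary allylic alcohol under nucleophilic catalysis; no stereocentre is touched.

Step 4
Reactants: 5 (S,E)-6-(tert-butyldimethylsilyloxy)-4-methylhex-3-en-2-yl propanoate
Product: 9 (3S,4R)-3,4-dimethyl-4-[(E)-prop-1-enyl]oxan-2-one, via lithium enolate 6 (not isolated), via silyl ketene acetal 7 (not isolated), via trimethylsilyl ester 8 (not isolated)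
Conditions: LiN(iPr)2, THF–N,N'-dimethylpropyleneurea (4:1), −78 °C; Me3SiCl, −78 °C → 60 °C; then 1 M HCl, THF, rt
Reagents that add atoms: none
Why: Ireland–Claisen rearrangement; the polar co-solvent gives the enolate with methyl cis to O–Li, hence the (Z)-silyl ketene acetal, and a chair transition state with the carbinol methyl equatorial transfers the (S)-centre to C9 (R) and C8 (S) and leaves an (E)-propenyl group. Acid then cleaves both silyl groups and the δ-hydroxy acid lactonises.

Step 5
Reactants: 9 (3S,4R)-3,4-dimethyl-4-[(E)-prop-1-enyl]oxan-2-one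
Product: 10 (2S,3R)-2,3-dimethyl-3-[(E)-prop-1-enyl]pentane-1,5-diol
Conditions: LiAlH4, THF, 0 °C → rt
Reagents that add atoms: none
Why: Hydride reduction of a lactone to the diol; this swaps the oxidation levels of the two chain ends for the next step.

Step 6
Reactants: 10 (2S,3R)-2,3-dimethyl-3-[(E)-prop-1-enyl]pentane-1,5-diol
Product: 12 (4R,5S)-4,5-dimethyl-4-[(E)-prop-1-enyl]oxan-2-one, via lactol 11 (not isolated)
Conditions: 2,2,6,6-tetramethylpiperidin-1-oxyl (0.2 equiv), PhI(OAc)2, CH2Cl2, rt
Reagents that add atoms: none
Why: Oxoammonium-mediated oxidative lactonisation; the less hindered primary alcohol (future C12, on a CH2) is oxidised first, the aldehyde is trapped by the β-branched C7 hydroxyl as the lactol, and this is oxidised on to the lactone.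

Step 7
Reactants: 13 3-bromofuran
Product: 15 3-bromo-2-iodofuran, via 3-bromo-2-lithiofuran 14 (not isolated)
Conditions: LiN(iPr)2, THF, −78 °C; then I2, −78 °C → rt
Reagents that add atoms: iodine, II
Why: Directed deprotonation of 3-bromofuran occurs at C2, the position flanked by oxygen and bromine; iodine traps the anion.

Step 8
Reactants: 15 3-bromo-2-iodofuran
Product: 16 [(3-bromofuran-2-yl)ethynyl]trimethylsilane
Conditions: HC≡CSiMe3, PdCl2(PPh3)2 (2 mol %), CuI (4 mol %), Et3N, THF, rt
Reagents that add atoms: ethynyltrimethylsilane, C#C[Si](C)(C)C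
Why: Sonogashira coupling; oxidative addition into the C–I bond is much faster than into the C–Br bond at room temperature, so only C2 is alkynylated.

Step 9
Reactants: 16 [(3-bromofuran-2-yl)ethynyl]trimethylsilane; 12 (4R,5S)-4,5-dimethyl-4-[(E)-prop-1-enyl]oxan-2-one
Product: 18 (3R,4S)-5-hydroxy-3,4-dimethyl-3-[(E)-prop-1-enyl]-1-{2-[(trimethylsilyl)ethynyl]furan-3-yl}pentan-1-one, via furyllithium 17 (not isolated)
Conditions: 16, n-BuLi, Et2O, −78 °C; then 12, −78 °C; aq. NH4Cl
Reagents that add atoms: none
Why: Bromine–lithium exchange is faster than attack at silicon; the 3-furyllithium adds once to the δ-lactone because the tetrahedral lithium lactolate persists until the quench. Ring opening gives the C12 ketone and frees the C7 alcohol (the product may sit partly as its lactol).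

Step 10
Reactants: 18 (3R,4S)-5-hydroxy-3,4-dimethyl-3-[(E)-prop-1-enyl]-1-{2-[(trimethylsilyl)ethynyl]furan-3-yl}pentan-1-one
Product: 19 (2S,3R)-2,3-dimethyl-5-oxo-3-[(E)-prop-1-enyl]-5-{2-[(trimethylsilyl)ethynyl]furan-3-yl}pentanal
Conditions: Dess–Martin periodinane, NaHCO3, CH2Cl2, 0 °C → rt
Reagents that add atoms: none
Why: Buffered Dess–Martin oxidation of a primary alcohol; the α-centre next to the quaternary carbon is not expected to epimerise under these neutral conditions.

Step 11
Reactants: 20 1-(tert-butyldimethylsilyloxy)propan-2-one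
Product: 22 tert-butyldimethyl{[2-(trimethylsilyloxy)prop-2-en-1-yl]oxy}silane, via lithium enolate 21 (not isolated)
Conditions: LiN(iPr)2, THF, −78 °C; then Me3SiCl, −78 °C → 0 °C
Reagents that add atoms: chlorotrimethylsilane, C[Si](C)(C)Cl
Why: Kinetic deprotonation takes the unhindered methyl group rather than the methylene shielded by the bulky silyl ether; O-silylation fixes the terminal enol silane.

Step 12
Reactants: 19 (2S,3R)-2,3-dimethyl-5-oxo-3-[(E)-prop-1-enyl]-5-{2-[(trimethylsilyl)ethynyl]furan-3-yl}pentanal; 22 tert-butyldimethyl{[2-(trimethylsilyloxy)prop-2-en-1-yl]oxy}silane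
Product: 23 (4S,5S,6R)-1-(tert-butyldimethylsilyloxy)-4-hydroxy-5,6-dimethyl-6-[(E)-prop-1-enyl]-8-{2-[(trimethylsilyl)ethynyl]furan-3-yl}octane-2,8-dione
Conditions: BF3·OEt2, CH2Cl2, −78 °C
Reagents that add atoms: none
Why: Mukaiyama aldol through an open transition state; Felkin–Anh attack anti to the quaternary C9 on the α-methyl aldehyde should give the 7,8-syn carbinol (7S, the future 7β-hydroxyl), and the aldehyde is far more electrophilic than the furyl ketone.

Step 13
Reactants: 23 (4S,5S,6R)-1-(tert-butyldimethylsilyloxy)-4-hydroxy-5,6-dimethyl-6-[(E)-prop-1-enyl]-8-{2-[(trimethylsilyl)ethynyl]furan-3-yl}octane-2,8-dione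
Product: 24 (4S,5S,6R)-8-(2-ethynylfuran-3-yl)-1,4-dihydroxy-5,6-dimethyl-6-[(E)-prop-1-enyl]octane-2,8-dione
Conditions: Bu4NF, AcOH, THF, 0 °C → rt
Reagents that add atoms: none
Why: Fluoride cleaves the primary silyl ether and the alkynylsilane; acetic acid buffers the medium so that the β-hydroxy ketone does not undergo retro-aldol cleavage or dehydration.

Step 14
Reactants: 24 (4S,5S,6R)-8-(2-ethynylfuran-3-yl)-1,4-dihydroxy-5,6-dimethyl-6-[(E)-prop-1-enyl]octane-2,8-dione
Product: 26 4-{(2S,3S,4R)-6-(2-ethynylfuran-3-yl)-2-hydroxy-3,4-dimethyl-6-oxo-4-[(E)-prop-1-enyl]hexyl}furan-2(5H)-one, via phosphoranylidene ester 25 (not isolated)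
Conditions: Ph3P=C=C=O (1.1 equiv), toluene, 80 °C
Reagents that add atoms: (triphenylphosphoranylidene)ketene, O=C=C=P(c1ccccc1)(c1ccccc1)c1ccccc1
Why: Butenolide synthesis with the Bestmann ylide: the primary α-ketol hydroxyl adds to the ketene to give the phosphoranylidene ester, which closes by intramolecular Wittig olefination on the adjacent ketone. The hindered secondary C7 hydroxyl should react more slowly.

Step 15
Reactants: 26 4-{(2S,3S,4R)-6-(2-ethynylfuran-3-yl)-2-hydroxy-3,4-dimethyl-6-oxo-4-[(E)-prop-1-enyl]hexyl}furan-2(5H)-one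
Product: 27 (6R)-6-[(2S,3S)-3-hydroxy-4-(5-oxo-2,5-dihydrofuran-3-yl)butan-2-yl]-6-methyl-8-vinyl-5,6-dihydro-4H-cyclohepta[b]furan-4-one
Conditions: (H2IMes)(PCy3)Cl2Ru=CHPh (second-generation Grubbs catalyst, 10 mol %), ethylene (1 atm), toluene, 60 °C
Reagents that add atoms: ethylene, C=C
Why: Ring-closing enyne metathesis in the exo mode: the ruthenium methylidene kept alive by ethylene adds to the terminal alkyne, and the vinylcarbene closes onto the propenyl group, so the seven-membered ring and its 1-vinyl diene arise together with loss of propene. The electron-poor trisubstituted butenolide alkene is inert.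

Step 16
Reactants: 27 (6R)-6-[(2S,3S)-3-hydroxy-4-(5-oxo-2,5-dihydrofuran-3-yl)butan-2-yl]-6-methyl-8-vinyl-5,6-dihydro-4H-cyclohepta[b]furan-4-one
Product: 28 7β-hydroxy-12-oxo-15,16-epoxy-1,16-cyclocleroda-1,13(16),14-trien-18,19-olide (4βH,10βH; C17, C19 and C20 α)
Conditions: toluene (0.01 M), 2,6-di-tert-butyl-4-methylphenol (0.1 equiv), 160 °C, sealed tube
Reagents that add atoms: none
Why: Thermal, concerted but asynchronous normal-demand [4+2] of a 1,7,9-decatriene: the diene C3=C2–C1=C10, raised in energy by the furan on C1, adds suprafacially to the butenolide C4=C5 and forms C5–C10 and C3–C4; the closest known reactions are intramolecular Diels–Alder reactions of decatrienes with 4-substituted butenolides and other β,β-disubstituted dienophiles that create an angular quaternary carbon. Ring B is the six-membered ring of the cycloaddition itself (C1, C2, C3 from the diene, C4 and C5 from the dienophile, C10), and ring A is closed in the fused mode as a six-membered ring by the four-atom tether C9–C8–C7–C6 in a chair-like arrangement. C4 and C5 are fixed cis (cis-fused lactone) by the cyclic dienophile. C5 relative to C10: the tether leaves C10 from the outside position of the diene and is trans to the lactone carbonyl on the dienophile, so the carbonyl-endo transition state gives the trans A/B fusion (C19 α, H-10 β). C10 relative to C9: the dienophile reaches one diene face with C20 axial and C11 equatorial on the forming chair and the other face with C11 axial; in the first chair the 7β-hydroxyl and the C8 methyl are both equatorial, in the second both are axial and the hydroxyl is syn to C11 and C19, so the first is expected to prevail and puts H-10 trans to C20. The selectivity needed is therefore endo addition on the diene face anti to C11, and it is secured by the ring-fixed dienophile geometry, the outside tether position and the two equatorial tether substituents. The new C1=C2 alkene remains conjugated with the furan, and the acyl-substituted furan itself is not expected to act as a diene.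

Step 17
Reactants: 28 7β-hydroxy-12-oxo-15,16-epoxy-1,16-cyclocleroda-1,13(16),14-trien-18,19-olide
Product: 29 7,12-dioxo-15,16-epoxy-1,16-cyclocleroda-1,13(16),14-trien-18,19-olide (4βH,10βH)
Conditions: Dess–Martin periodinane, NaHCO3, CH2Cl2, rt
Reagents that add atoms: none
Why: Dess–Martin oxidation of the secondary alcohol removes the temporary 7β centre; the equatorial C8 methyl is the stable arrangement next to the new ketone.

Step 18
Reactants: 29 7,12-dioxo-15,16-epoxy-1,16-cyclocleroda-1,13(16),14-trien-18,19-olide
Product: 31 4β-(phenylselanyl)-7,12-dioxo-15,16-epoxy-1,16-cyclocleroda-1,13(16),14-trien-18,19-olide, via trilithium enolate 30 (not isolated)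
Conditions: 29 added to LiN(iPr)2 (3.5 equiv), THF, −78 → −40 °C; PhSeSePh, N,N'-dimethylpropyleneurea, −78 → −20 °C; aq. NH4Cl
Reagents that add atoms: diphenyl diselenide, c1ccccc1[Se][Se]c1ccccc1
Why: Excess amide base converts both ketones (at C6 and C11) and the lactone (at C4) into enolates; diphenyl diselenide selenenylates lactone and ester enolates but not ketone enolates, so only C4 reacts, from the β face because the lactone must stay cis-fused. The ketone enolates are reprotonated on work-up.

Step 19
Reactants: 31 4β-(phenylselanyl)-7,12-dioxo-15,16-epoxy-1,16-cyclocleroda-1,13(16),14-trien-18,19-olide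
Product: 33 7α-acetoxy-12-oxo-4β-(phenylselanyl)-15,16-epoxy-1,16-cyclocleroda-1,13(16),14-trien-18,19-olide, via lithium alkoxide 32 (not isolated)
Conditions: Li[HB(sBu)3], THF, −78 °C; then Ac2O, 4-(dimethylamino)pyridine, pyridine, −78 °C → rt
Reagents that add atoms: acetic anhydride, CC(=O)OC(C)=O
Why: The α face of the C7 ketone is closed by the syn-axial C19 and C20, so the bulky hydride attacks equatorially from the β face and gives the axial 7α-alkoxide; the saturated ring ketone should react before the hindered, furan-conjugated C12 ketone. The alkoxide is far more nucleophilic than the neutral axial alcohol and is acetylated in the same flask.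

Step 20
Reactants: 33 7α-acetoxy-12-oxo-4β-(phenylselanyl)-15,16-epoxy-1,16-cyclocleroda-1,13(16),14-trien-18,19-olide
Product: 36 7α-acetoxy-2α,12-dihydroxy-15,16-epoxy-1,16-cyclocleroda-3,13(16),14-trien-18,19-olide (1αH expected; both C12 epimers), via alkylborane 34 (not isolated), via selenoxide 35 (not isolated)
Conditions: BH3·THF (excess), THF, 0 °C → rt; then 30 % H2O2, pH 7 phosphate buffer, pyridine, 0 °C → rt
Reagents that add atoms: hydrogen peroxide, OO
Why: Hydroboration–oxidation places boron on the less substituted C2 and hydrogen on C1 by syn addition, as for 1-arylcycloalkenes; the oxidative work-up also converts the selenide into the selenoxide, which undergoes syn-elimination toward C3, the only carbon with β-hydrogens. Excess borane may reduce the C12 ketone, which step 21 reverses; the axial 4β-selanyl group and the strain of an axial C16 should favour α-face attack, but neither new centre is relied on.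

Step 21
Reactants: 36 7α-acetoxy-2α,12-dihydroxy-15,16-epoxy-1,16-cyclocleroda-3,13(16),14-trien-18,19-olide
Product: 37 7α-acetoxy-2,12-dioxo-15,16-epoxy-1,16-cyclocleroda-3,13(16),14-trien-18,19-olide (1αH,10βH)
Conditions: Dess–Martin periodinane (3 equiv), NaHCO3, CH2Cl2, rt; then 1,8-diazabicyclo[5.4.0]undec-7-ene (0.2 equiv), rt
Reagents that add atoms: none
Why: Dess–Martin oxidation of the allylic C2 and furylic C12 carbinols gives the ene-dione and restores the C12 ketone; the amidine base equilibrates C1 (α to the C2 ketone and vinylogous to C12 through the furan) to the trans B/C fusion with C16 equatorial, whatever the face of the hydroboration.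

Step 22
Reactants: 37 7α-acetoxy-2,12-dioxo-15,16-epoxy-1,16-cyclocleroda-3,13(16),14-trien-18,19-olide
Product: 38 7α-acetoxy-2α-hydroxy-12-oxo-15,16-epoxy-1,16-cyclocleroda-3,13(16),14-trien-18,19-olide (1αH,10βH; the target, CNP0182929.1)
Conditions: NaBH4 (1.0 equiv), CeCl3·7H2O, MeOH, −78 °C
Reagents that add atoms: none
Why: Luche 1,2-reduction of the doubly activated C2 carbonyl; axial hydride attack from the β face, where only H-10 is syn-axial, gives the equatorial 2α-alcohol. The hindered, furan-deactivated C12 ketone, the acetate and the lactone should not react at −78 °C.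

**Compound list**

1 | tert-butyl(but-3-yn-1-yloxy)dimethylsilane | C#CCCO[Si](C)(C)C(C)(C)C | starting material
2 | (E)-[4-(tert-butyldimethylsilyloxy)-2-methylbut-1-enyl]dimethylalane | C[Al](C)/C=C(\C)CCO[Si](C)(C)C(C)(C)C | intermediate
3 | (E)-6-(tert-butyldimethylsilyloxy)-4-methylhex-3-en-2-one | CC(=O)/C=C(\C)CCO[Si](C)(C)C(C)(C)C | intermediate
4 | (S,E)-6-(tert-butyldimethylsilyloxy)-4-methylhex-3-en-2-ol | C[C@H](O)/C=C(\C)CCO[Si](C)(C)C(C)(C)C | intermediate
5 | (S,E)-6-(tert-butyldimethylsilyloxy)-4-methylhex-3-en-2-yl propanoate | CCC(=O)O[C@@H](C)/C=C(\C)CCO[Si](C)(C)C(C)(C)C | intermediate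
6 | lithium (Z)-enolate of propanoate 5 (methyl cis to O–Li) | [Li+].C/C=C(\[O-])O[C@@H](C)/C=C(\C)CCO[Si](C)(C)C(C)(C)C | intermediate
7 | (Z)-trimethylsilyl ketene acetal of propanoate 5 | C/C=C(\O[Si](C)(C)C)O[C@@H](C)/C=C(\C)CCO[Si](C)(C)C(C)(C)C | intermediate
8 | trimethylsilyl (2S,3R,4E)-3-[2-(tert-butyldimethylsilyloxy)ethyl]-2,3-dimethylhex-4-enoate | C/C=C/[C@@](C)(CCO[Si](C)(C)C(C)(C)C)[C@H](C)C(=O)O[Si](C)(C)C | intermediate
9 | (3S,4R)-3,4-dimethyl-4-[(E)-prop-1-enyl]oxan-2-one | C/C=C/[C@@]1(C)CCOC(=O)[C@H]1C | intermediate
10 | (2S,3R)-2,3-dimethyl-3-[(E)-prop-1-enyl]pentane-1,5-diol | C/C=C/[C@@](C)(CCO)[C@H](C)CO | intermediate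
11 | (4R,5S)-4,5-dimethyl-4-[(E)-prop-1-enyl]oxan-2-ol (lactol, both C2 epimers) | C/C=C/[C@@]1(C)CC(O)OC[C@H]1C | intermediate
12 | (4R,5S)-4,5-dimethyl-4-[(E)-prop-1-enyl]oxan-2-one | C/C=C/[C@@]1(C)CC(=O)OC[C@H]1C | intermediate
13 | 3-bromofuran | Brc1ccoc1 | starting material
14 | 3-bromo-2-lithiofuran | [Li]c1occc1Br | intermediate
15 | 3-bromo-2-iodofuran | Ic1occc1Br | intermediate
16 | [(3-bromofuran-2-yl)ethynyl]trimethylsilane | C[Si](C)(C)C#Cc1occc1Br | intermediate
17 | {2-[(trimethylsilyl)ethynyl]furan-3-yl}lithium | [Li]c1ccoc1C#C[Si](C)(C)C | intermediate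
18 | (3R,4S)-5-hydroxy-3,4-dimethyl-3-[(E)-prop-1-enyl]-1-{2-[(trimethylsilyl)ethynyl]furan-3-yl}pentan-1-one | C/C=C/[C@@](C)(CC(=O)c1ccoc1C#C[Si](C)(C)C)[C@H](C)CO | intermediate
19 | (2S,3R)-2,3-dimethyl-5-oxo-3-[(E)-prop-1-enyl]-5-{2-[(trimethylsilyl)ethynyl]furan-3-yl}pentanal | C/C=C/[C@@](C)(CC(=O)c1ccoc1C#C[Si](C)(C)C)[C@H](C)C=O | intermediate
20 | 1-(tert-butyldimethylsilyloxy)propan-2-one | CC(=O)CO[Si](C)(C)C(C)(C)C | starting material
21 | lithium 3-(tert-butyldimethylsilyloxy)prop-1-en-2-olate | [Li+].C=C([O-])CO[Si](C)(C)C(C)(C)C | intermediate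
22 | tert-butyldimethyl{[2-(trimethylsilyloxy)prop-2-en-1-yl]oxy}silane | C=C(O[Si](C)(C)C)CO[Si](C)(C)C(C)(C)C | intermediate
23 | (4S,5S,6R)-1-(tert-butyldimethylsilyloxy)-4-hydroxy-5,6-dimethyl-6-[(E)-prop-1-enyl]-8-{2-[(trimethylsilyl)ethynyl]furan-3-yl}octane-2,8-dione | C/C=C/[C@@](C)(CC(=O)c1ccoc1C#C[Si](C)(C)C)[C@H](C)[C@@H](O)CC(=O)CO[Si](C)(C)C(C)(C)C | intermediate
24 | (4S,5S,6R)-8-(2-ethynylfuran-3-yl)-1,4-dihydroxy-5,6-dimethyl-6-[(E)-prop-1-enyl]octane-2,8-dione | C/C=C/[C@@](C)(CC(=O)c1ccoc1C#C)[C@H](C)[C@@H](O)CC(=O)CO | intermediate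
25 | (4S,5S,6R)-8-(2-ethynylfuran-3-yl)-4-hydroxy-5,6-dimethyl-2,8-dioxo-6-[(E)-prop-1-enyl]octyl (triphenylphosphoranylidene)acetate | C/C=C/[C@@](C)(CC(=O)c1ccoc1C#C)[C@H](C)[C@@H](O)CC(=O)COC(=O)C=P(c1ccccc1)(c1ccccc1)c1ccccc1 | intermediate
26 | 4-{(2S,3S,4R)-6-(2-ethynylfuran-3-yl)-2-hydroxy-3,4-dimethyl-6-oxo-4-[(E)-prop-1-enyl]hexyl}furan-2(5H)-one | C/C=C/[C@@](C)(CC(=O)c1ccoc1C#C)[C@H](C)[C@@H](O)CC1=CC(=O)OC1 | intermediate
27 | (6R)-6-[(2S,3S)-3-hydroxy-4-(5-oxo-2,5-dihydrofuran-3-yl)butan-2-yl]-6-methyl-8-vinyl-5,6-dihydro-4H-cyclohepta[b]furan-4-one | C=CC1=C[C@](C)([C@H](C)[C@@H](O)CC3=CC(=O)OC3)CC(=O)c2ccoc12 | intermediate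
28 | 7β-hydroxy-12-oxo-15,16-epoxy-1,16-cyclocleroda-1,13(16),14-trien-18,19-olide (4βH,10βH; C17, C19, C20 α) | O[C@H]1C[C@@]23COC(=O)[C@@H]2CC=C2c4occc4C(=O)C[C@@](C)([C@@H]1C)[C@@H]23 | intermediate
29 | 7,12-dioxo-15,16-epoxy-1,16-cyclocleroda-1,13(16),14-trien-18,19-olide (4βH,10βH) | O=C1C[C@@]23COC(=O)[C@@H]2CC=C2c4occc4C(=O)C[C@@](C)([C@@H]1C)[C@@H]23 | intermediate
30 | trilithium salt of 29 (C6–C7 and C11–C12 ketone enolates, C4–C18 lactone enolate) | [Li+].[Li+].[Li+].[O-]C1=C[C@@]23COC([O-])=C2CC=C2c4occc4C([O-])=C[C@@](C)([C@@H]1C)[C@@H]23 | intermediate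
31 | 4β-(phenylselanyl)-7,12-dioxo-15,16-epoxy-1,16-cyclocleroda-1,13(16),14-trien-18,19-olide | O=C1C[C@@]23COC(=O)[C@]2([Se]c5ccccc5)CC=C2c4occc4C(=O)C[C@@](C)([C@@H]1C)[C@@H]23 | intermediate
32 | lithium 7α-alkoxide of 12-oxo-4β-(phenylselanyl)-15,16-epoxy-1,16-cyclocleroda-1,13(16),14-trien-18,19-olide | [Li+].[O-][C@@H]1C[C@@]23COC(=O)[C@]2([Se]c5ccccc5)CC=C2c4occc4C(=O)C[C@@](C)([C@@H]1C)[C@@H]23 | intermediate
33 | 7α-acetoxy-12-oxo-4β-(phenylselanyl)-15,16-epoxy-1,16-cyclocleroda-1,13(16),14-trien-18,19-olide | CC(=O)O[C@@H]1C[C@@]23COC(=O)[C@]2([Se]c5ccccc5)CC=C2c4occc4C(=O)C[C@@](C)([C@@H]1C)[C@@H]23 | intermediate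
34 | 7α-acetoxy-2α-boranyl-12-(boranyloxy)-4β-(phenylselanyl)-15,16-epoxy-1,16-cyclocleroda-13(16),14-dien-18,19-olide (1αH expected; C12 not defined) | CC(=O)O[C@@H]1C[C@@]23COC(=O)[C@]2([Se]c5ccccc5)C[C@H](B)[C@H]2c4occc4C(OB)C[C@@](C)([C@@H]1C)[C@@H]23 | intermediate
35 | 7α-acetoxy-2α,12-dihydroxy-4β-(phenylseleninyl)-15,16-epoxy-1,16-cyclocleroda-13(16),14-dien-18,19-olide | CC(=O)O[C@@H]1C[C@@]23COC(=O)[C@]2([Se](=O)c5ccccc5)C[C@H](O)[C@H]2c4occc4C(O)C[C@@](C)([C@@H]1C)[C@@H]23 | intermediate
36 | 7α-acetoxy-2α,12-dihydroxy-15,16-epoxy-1,16-cyclocleroda-3,13(16),14-trien-18,19-olide (1αH expected; both C12 epimers) | CC(=O)O[C@@H]1C[C@@]23COC(=O)C2=C[C@H](O)[C@H]2c4occc4C(O)C[C@@](C)([C@@H]1C)[C@@H]23 | intermediate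
37 | 7α-acetoxy-2,12-dioxo-15,16-epoxy-1,16-cyclocleroda-3,13(16),14-trien-18,19-olide (1αH,10βH) | CC(=O)O[C@@H]1C[C@@]23COC(=O)C2=CC(=O)[C@H]2c4occc4C(=O)C[C@@](C)([C@@H]1C)[C@@H]23 | intermediate
38 | 7α-acetoxy-2α-hydroxy-12-oxo-15,16-epoxy-1,16-cyclocleroda-3,13(16),14-trien-18,19-olide (1αH,10βH; CNP0182929.1) | CC(=O)O[C@@H]1C[C@@]23COC(=O)C2=C[C@H](O)[C@H]2c4occc4C(=O)C[C@@](C)([C@@H]1C)[C@@H]23 | target

**Step count and risks**

Total: 22 steps. Longest linear sequence: 19 steps (steps 1–6, 9, 10 and 12–22, from alkyne 1); steps 7, 8 and 11 are side branches.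

**Step 16 (key step).** The most likely failure is loss of selectivity at the temperature the hindered cycloaddition needs. The bond to the new quaternary C5 forms next to the quaternary C9, so the reaction may be slow enough for the exo mode or the other diene face to compete, and for the butenolide to drift out of conjugation. The fallback activates the dienophile with a removable α-chlorine, which lowers its LUMO and, by sitting exo, disfavours the carbonyl-exo mode. It sets out from diol 24:
- esterification of the primary hydroxyl with 2-chloro-2-(diethoxyphosphoryl)acetic acid (N,N'-dicyclohexylcarbodiimide, 4-(dimethylamino)pyridine) gives the phosphonoacetate F1;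
- intramolecular Horner–Wadsworth–Emmons closure (LiCl, iPr2NEt, MeCN) gives the 3-chlorobutenolide F2;
- enyne metathesis as in step 15 gives the chloro triene F3;
- cycloaddition at lower temperature gives the 4β-chloro adduct F4;
- reductive dechlorination with Zn in AcOH protonates the zinc enolate to the cis-fused lactone and returns to the route at 28.

**Step 15.** The ring may close in the endo mode to the eight-membered isomer once the alkyne has exchanged with ethylene. The catalyst may stall at the hindered alkene next to the quaternary carbon, and incomplete exchange of ethylidene for methylidene would cap the diene with a methyl group. The fallback separates ring closure from diene construction and sets out from 26: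
- semihydrogenation of the alkyne (H2, Pd/CaCO3 poisoned with Pb(OAc)2, quinoline) gives the 2-vinylfuran F5;
- ordinary diene ring-closing metathesis with (H2IMes)(PCy3)Cl2Ru=CHPh gives the cyclohepta[b]furanone F6 with a C1=C10 alkene that carries hydrogen on C1;
- pyridinium tribromide at low temperature gives the dibromide F7;
- 1,8-diazabicyclo[5.4.0]undec-7-ene removes the acidic furylic proton and gives the 1-bromoalkene F8;
- Stille coupling with tributyl(vinyl)stannane (Pd(PPh3)4, CuI, DMF) returns to the route at 27.

**Step 18.** The C4–H is tertiary and flanked by the quaternary C5, so lactone enolate formation may be incomplete. The two ketone enolates may undergo aldol chemistry or epimerise C8 on reprotonation. The fallback carries the leaving group on C4 from the dienophile instead: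
- it sets out from 24 and runs through F1, F2, F3 and F4 as described for step 16, but keeps the chlorine;
- Dess–Martin oxidation gives the 7-ketone F9;
- Li[HB(sBu)3] followed by Ac2O gives the 7α-acetate F10;
- hydroboration–oxidation gives the chloro diol F11;
- Dess–Martin oxidation followed by 1,8-diazabicyclo[5.4.0]undec-7-ene oxidises both carbinols, eliminates HCl from the β-chloro ketone and equilibrates C1, returning to the route at 37.

**Step 19.** The hydride may also reduce the C12 ketone if the C7 ketone is slower than expected, and in-flask acetylation would then fix the error as a diacetate. The crowded alkoxide may also acetylate incompletely. The fallback sets out from 31: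
- reduction followed by aqueous work-up gives the 7α-alcohol F12;
- any C12 carbinol is re-oxidised selectively as a furylic alcohol with MnO2;
- the neutral axial alcohol is acetylated under Lewis-acid catalysis (Ac2O, Sc(OTf)3, MeCN, −20 °C), returning to the route at 33.

**Step 20.** Borane may reduce the acetate or the lactone in the time the hindered, electron-poor alkene needs. Boron may add in part at the furylic carbon, and the peroxide work-up may attack the furan. The fallback avoids borane and sets out from 33:
- H2O2 and pyridine at 0 °C oxidise the selenide, and elimination gives the dienyl lactone F13;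
- dimethyldioxirane epoxidises the electron-rich furan-conjugated C1=C2 alkene to the vinyl epoxide F14;
- BF3·OEt2 at −78 °C opens the epoxide at the furyl-stabilised C1 and a 1,2-hydride shift from C2 (Meinwald rearrangement) gives the C2 ketone, which after equilibration with 1,8-diazabicyclo[5.4.0]undec-7-ene returns to the route at 37.

## Further compounds

F1 | step 16 | (4S,5S,6R)-8-(2-ethynylfuran-3-yl)-4-hydroxy-5,6-dimethyl-2,8-dioxo-6-[(E)-prop-1-enyl]octyl 2-chloro-2-(diethoxyphosphoryl)acetate | C/C=C/[C@@](C)(CC(=O)c1ccoc1C#C)[C@H](C)[C@@H](O)CC(=O)COC(=O)C(Cl)P(=O)(OCC)OCC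
F2 | step 16 | 3-chloro-4-{(2S,3S,4R)-6-(2-ethynylfuran-3-yl)-2-hydroxy-3,4-dimethyl-6-oxo-4-[(E)-prop-1-enyl]hexyl}furan-2(5H)-one | C/C=C/[C@@](C)(CC(=O)c1ccoc1C#C)[C@H](C)[C@@H](O)CC1=C(Cl)C(=O)OC1
F3 | step 16 | (6R)-6-[(2S,3S)-4-(4-chloro-5-oxo-2,5-dihydrofuran-3-yl)-3-hydroxybutan-2-yl]-6-methyl-8-vinyl-5,6-dihydro-4H-cyclohepta[b]furan-4-one | C=CC1=C[C@](C)([C@H](C)[C@@H](O)CC3=C(Cl)C(=O)OC3)CC(=O)c2ccoc12
F4 | step 16 | 4β-chloro-7β-hydroxy-12-oxo-15,16-epoxy-1,16-cyclocleroda-1,13(16),14-trien-18,19-olide | O[C@H]1C[C@@]23COC(=O)[C@]2(Cl)CC=C2c4occc4C(=O)C[C@@](C)([C@@H]1C)[C@@H]23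
F5 | step 15 | 4-{(2S,3S,4R)-2-hydroxy-3,4-dimethyl-6-oxo-4-[(E)-prop-1-enyl]-6-(2-vinylfuran-3-yl)hexyl}furan-2(5H)-one | C/C=C/[C@@](C)(CC(=O)c1ccoc1C=C)[C@H](C)[C@@H](O)CC1=CC(=O)OC1
F6 | step 15 | (6R)-6-[(2S,3S)-3-hydroxy-4-(5-oxo-2,5-dihydrofuran-3-yl)butan-2-yl]-6-methyl-5,6-dihydro-4H-cyclohepta[b]furan-4-one | O=C1C[C@@](C)([C@H](C)[C@@H](O)CC3=CC(=O)OC3)C=Cc2occc12
F7 | step 15 | (6S)-7,8-dibromo-6-[(2S,3S)-3-hydroxy-4-(5-oxo-2,5-dihydrofuran-3-yl)butan-2-yl]-6-methyl-5,6,7,8-tetrahydro-4H-cyclohepta[b]furan-4-one (trans dibromide, configuration at C7 and C8 not defined) | O=C1C[C@@](C)([C@H](C)[C@@H](O)CC3=CC(=O)OC3)C(Br)C(Br)c2occc12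
F8 | step 15 | (6S)-8-bromo-6-[(2S,3S)-3-hydroxy-4-(5-oxo-2,5-dihydrofuran-3-yl)butan-2-yl]-6-methyl-5,6-dihydro-4H-cyclohepta[b]furan-4-one | O=C1C[C@@](C)([C@H](C)[C@@H](O)CC3=CC(=O)OC3)C=C(Br)c2occc12
F9 | step 18 | 4β-chloro-7,12-dioxo-15,16-epoxy-1,16-cyclocleroda-1,13(16),14-trien-18,19-olide | O=C1C[C@@]23COC(=O)[C@]2(Cl)CC=C2c4occc4C(=O)C[C@@](C)([C@@H]1C)[C@@H]23
F10 | step 18 | 7α-acetoxy-4β-chloro-12-oxo-15,16-epoxy-1,16-cyclocleroda-1,13(16),14-trien-18,19-olide | CC(=O)O[C@@H]1C[C@@]23COC(=O)[C@]2(Cl)CC=C2c4occc4C(=O)C[C@@](C)([C@@H]1C)[C@@H]23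
F11 | step 18 | 7α-acetoxy-4β-chloro-2α,12-dihydroxy-15,16-epoxy-1,16-cyclocleroda-13(16),14-dien-18,19-olide (1αH expected; both C12 epimers) | CC(=O)O[C@@H]1C[C@@]23COC(=O)[C@]2(Cl)C[C@H](O)[C@H]2c4occc4C(O)C[C@@](C)([C@@H]1C)[C@@H]23
F12 | step 19 | 7α-hydroxy-12-oxo-4β-(phenylselanyl)-15,16-epoxy-1,16-cyclocleroda-1,13(16),14-trien-18,19-olide | O[C@@H]1C[C@@]23COC(=O)[C@]2([Se]c5ccccc5)CC=C2c4occc4C(=O)C[C@@](C)([C@@H]1C)[C@@H]23
F13 | step 20 | 7α-acetoxy-12-oxo-15,16-epoxy-1,16-cyclocleroda-1,3,13(16),14-tetraen-18,19-olide | CC(=O)O[C@@H]1C[C@@]23COC(=O)C2=CC=C2c4occc4C(=O)C[C@@](C)([C@@H]1C)[C@@H]23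
F14 | step 20 | 7α-acetoxy-1,2-epoxy-12-oxo-15,16-epoxy-1,16-cyclocleroda-3,13(16),14-trien-18,19-olide (epoxide face not defined) | CC(=O)O[C@@H]1C[C@@]23COC(=O)C2=CC4OC42c5occc5C(=O)C[C@@](C)([C@@H]1C)[C@@H]23
A1 | alternative 1 | trans-decalin alkenyl carboxylic acid with angular methyl (precursor of the C–H lactonisation) | CC(=O)O[C@@H]1C[C@@]2(C)C(C(=O)O)=C[C@H](O[Si](C)(C)C(C)(C)C)C[C@@H]2[C@@](C)(CC(=O)OC)[C@@H]1C
A2 | alternative 1 | trans-decalin butenolide | CC(=O)O[C@@H]1C[C@@]23COC(=O)C2=C[C@H](O[Si](C)(C)C(C)(C)C)C[C@@H]3[C@@](C)(CC(=O)OC)[C@@H]1C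
A3 | alternative 2 | ring B enone lactone carrying the 2-(2-bromofuran-3-yl)-2-oxoethyl chain on C9 | CC(=O)O[C@@H]1C[C@@]23COC(=O)C2=CC(=O)C[C@@H]3[C@@](C)(CC(=O)c2ccoc2Br)[C@@H]1C
A4 | alternative 2 | pentacyclic ring B ketone (same structure as 37) | CC(=O)O[C@@H]1C[C@@]23COC(=O)C2=CC(=O)[C@H]2c4occc4C(=O)C[C@@](C)([C@@H]1C)[C@@H]23
A5 | alternative 3 | 3-furyl diazomethyl ketone with exocyclic methylene at C9 | CC(=O)O[C@@H]1C[C@@]23COC(=O)C2=C[C@H](O[Si](C)(C)C(C)(C)C)[C@@H](c2occc2C(=O)C=[N+]=[N-])[C@@H]3C(=C)[C@@H]1C
A6 | alternative 3 | cyclopropane-bridged pentacycle | CC(=O)O[C@@H]1C[C@@]23COC(=O)C2=C[C@H](O[Si](C)(C)C(C)(C)C)[C@H]2c4occc4C(=O)[C@@H]5C[C@]5([C@@H]1C)[C@@H]23
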